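in all of them: L 0.40 mM

| flask | Q | G | remark |
|---|---|---|---|
| gamma | 0.20 M | 0.38 M | run made earlier |
| epsilon | 0.30 M | 0.38 M | run made earlier |
| flask | 0.40 M | 0.380 M |  |

- gamma (time / min: X / %): 12.0: 34.8; 25.0: 57.7; 40.0: 70.7; 50.0: 75.9; 60.0: 77.4; 80.0: 78.2
- epsilon (time / min: X / %): 6.00: 17.2; 10.0: 27.1; 15.0: 38.7; 25.0: 50.4; 40.0: 57.9; 80.0: 62.1

(standard deviation of a reading: 0.5 percentage points)

* apparent order in L when 30% of the Q are converted (percent change of the rate of making X for one percent more L charged)

At 80.0 min in gamma and 80.0 min in epsilon, X has stalled with Q still present: 21.8% of the Q charged in gamma, 37.9% in epsilon. Both runs charged 0.38 M of G. The stall is read here as the end of G, so whatever G did not give as X went to a side loss. The readings give a measure of that loss: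

split charge = Q charged × lost G / X at the stall = 0.312 M from epsilon, 0.286 M from gamma

This split charge, the Q charge at which G divides evenly between X and loss, is carried forward as the epsilon reading.

First order in L is the zero of the scale. It requires lost G to be small against standing G at 30% conversion. The flask charges 0.40 M, which is 1.28 times the split charge, so the reckoning here takes 0.780 of G lost per X made, an estimate that holds the ratio read at the stall constant along the run. At 30%:

X = 0.120 M, lost G = 0.0936 M, standing G = 0.166 M

One percent more L reaches that conversion about one percent sooner, with about one percent less G lost. Taking the rate as proportional to G and to L: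

order = 1 + lost G / standing G = 1.56

The forecast stands higher, at 1.8 with a range of 1 to 3.2, on a different ground: “more L delays the decay”.

The flask gives 1.4.

    J → L + X (k = 820 min⁻¹)
    Q + Z → J (k = 180 M⁻¹ min⁻¹)
    D ⇌ Z (K = 2.20, k = 3300 min⁻¹)
    G → E (k = 0.0400 min⁻¹)
    G + L → D (k = 230 M⁻¹ min⁻¹)

At 2.00 h this flask holds G, the limiting reagent, at 0% of its charge, with Q at 49.9% and E at 0.179 M. At 0.200 h this flask holds E at 0.120 M with X at 27.8% of the Q charged, which is 1.08 of E per X, against the 0.780 of the estimate. The split charge puts X at the stall at 53.4% of the Q charged in this flask, against 50.1%, and in gamma at 74.2%, against the 78.2% read.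

The runs come from a simulation with constants of no real substance; the scatter is artificial.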